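Blue and amber, both stopped at 20.0 min, already hold your quick number, and your hunch about the reagent charge stands up on them: amber, with more reagent, has less starting material left than blue. The flasks, the runs and the questions:

common to all: starting material 46 mM

| flask | reagent | remark | time |
|---|---|---|---|
| blue | 270 mM | run made earlier |  |
| amber | 440 mM | run made earlier |  |
| north-west | 410 mM |  | 20 min |
| north | 280 mM |  | 20 min |
| north-east | 180 mM |  | 20 min |

| run | time / min | starting material / % | isomer of the product / % | target / % | over-reaction product / % |
|---|---|---|---|---|---|
| blue | 4.00 | 78.8 | 0 | 20.7 | 0.2 |
| blue | 8.00 | 62.9 | 1.0 | 34.2 | 0.4 |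
| blue | 12.0 | 51.2 | 1.5 | 42.7 | 2.4 |
| blue | 15.0 | 45.9 | 3.9 | 46.9 | 2.8 |
| blue | 20.0 | 38.6 | 5.9 | 52.6 | 3.9 |
| amber | 2.00 | 81.5 | 0.1 | 18.7 | 0 |
| amber | 5.00 | 61.5 | 1.3 | 36.9 | 1.0 |
| amber | 10.0 | 40.5 | 3.1 | 53.4 | 4.1 |
| amber | 15.0 | 28.4 | 5.5 | 59.6 | 6.5 |
| amber | 20.0 | 22.1 | 7.9 | 61.9 | 9.4 |

(readings scatter by 0.5 percentage points)



- which of these there is most of at the end, counted by the starting material in it, north-west (over-reaction product / isomer of the product / target / starting material)
- which of these there is most of at the end, counted by the starting material in it, north (over-reaction product / isomer of the product / target / starting material)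
- which of these there is most of at the end, counted by the starting material in it, north-east (over-reaction product / isomer of the product / target / starting material)
- how much there is at the end of the one of these that leads, in percent of the starting material charged: north-west
- how much there is at the end of the one of these that leads, in percent of the starting material charged: north
- how much there is at the end of the one of these that leads, in percent of the starting material charged: north-east

Starting material is the limiting reagent: one reagent per starting material takes 17.0% of the blue charge and 10.5% of the amber charge. So we freeze the reagent at its charge c, which treats the decay as pseudo-first-order, and reckon from a, the fraction of starting material left at 20 min: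

g = −ln a / c

blue: 3.53 L mol⁻¹
amber: 3.43 L mol⁻¹
mean: 3.48 L mol⁻¹

The two runs differ by 2.72%, so we carry the mean, the exposure per unit of reagent over that fixed time. Then a = exp(−g c):

north-west: 24.0%
north: 37.8%
north-east: 53.5%

North-east leaves 46.5% for the products together, so starting material leads there. For the other two we subtract the isomer and over-reaction product of the nearer run, scaled by reagent. That leaves target leading at 59.9% in north-west and 52.1% in north.

The forecast scaled the same exponent with an effective order of about 0.94. It gave target at 60.7% (59.5% to 61.8%) in north-west, target at 53.5% (52.6% to 54.4%) in north, and 52.5% (50.5% to 54.5%) in north-east, “so starting material leads”. Our north-east figure runs 1.00 percentage point higher, and our north figure 1.4 points lower.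

The flask gave target at 60.6% in north-west, target at 52.9% in north and starting material at 51.8% in north-east, each inside the forecast's range.

starting material + reagent ⇌ target (K = 15.7 L mol⁻¹, k = 0.235 L mol⁻¹ min⁻¹); target ⇌ isomer of the product (K = 0.780, k = 0.00957 min⁻¹); reagent + target → over-reaction product (k = 0.0239 L mol⁻¹ min⁻¹) North-east ended with 87.2% of its reagent charge, and its own g reads 3.66 L mol⁻¹ against our 3.48 L mol⁻¹. Now take a flask like north-west but charged with 160 mM of reagent: g gives 57.3% starting material left, so starting material should lead. It ended with 55.6% starting material, which leads, and 38.5% target.

(The numbers in the tables are calculated from invented constants; scatter was added.)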